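## Structural features

The target is a cyclomyltaylane-type sesquiterpenoid triacetate: a tricyclo[2.2.1.0(2,6)]heptane (nortricyclene) cage fused to a cyclohexane (ring A) through the cage apex and one bridge carbon. Local numbering, used throughout: ring A is C1 (quaternary, bears C15H2OAc), C2 (CH2), C3 (CHOH), C4 (CHOAc), C5 (CMe2; methyls C12, C13) and C6 (quaternary apex); the one-carbon bridges C1, C7 (CH2) and C11 (CHOAc) run from C6 to the cyclopropane carbons C9, C8 and C10 (C10 bears methyl C14). C5, C6 and C1 are three contiguous quaternary carbons and C10 is a fourth; C6 is bonded only to carbon (C5, C1, C7, C11) and lies at the junction of all four rings. There are eight stereocentres (C1, C3, C4, C6, C8, C9, C10, C11): C6, C8, C9 and C10 follow from the cage once the sense at C1 is fixed (C15 points to the C7 bridge, C2 to the C11 bridge), whereas C3/C4 (cis diol; O3 axial and syn to C15 and to one C5 methyl, O4 equatorial and acetylated) and C11 (oxygen directed toward C7, away from ring A) are independent. Fragile features are the cyclopropylcarbinyl C11–O bond (ionisation, homoallyl rearrangement), three acetates next to a free cis hydroxyl (base, acyl migration) and, in precursors, a cyclopropyl ketone (no dissolving-metal or ketyl chemistry). The real difficulty is the fully substituted C6 together with the facial relationship between C15 on C1 and the C7–C8 bridge. The key step exploits the five-membered ring C1–C9–C10–C11–C6: with C11 at the ketone level it is a 2-methylcyclopentenone whose cross-conjugated silyl dienol ether is a cyclopentadiene with C6 and C9 as termini and C1 as its sp3 carbon, so the missing two-carbon bridge C7–C8 can be delivered across C6/C9 from the oxygen on C15.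

## Logic of the disconnections

25 ⇒ 24. The O4–acetyl bond is cut. O3 is axial and 1,3-syn to C15 and to a C5 methyl, whereas O4 is equatorial, so the last acylation needs no protecting group. The demand on the forward step is kinetic selectivity for O4 in a cis diol.

24 ⇒ 22 (through 23). The O11– and O15–acetyl bonds are cut and the isopropylidene acetal on O3/O4 is restored. This lets the hindered C11 carbinol be acylated under forcing conditions while the diol is masked. The acetal must then come off without ionising the cyclopropylcarbinyl acetate.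

22 ⇒ 21. The C11–H bond is cut (carbinol to ketone). The required C11 configuration is the more stable one, so an equilibrating hydride transfer can set it. The reduction must not open the cyclopropyl ketone.

21 ⇒ 19. The cyclopropane bond C8–C10 is cut and C8 is reconnected to O15 through a sulfonyl group; the C11 ketone becomes a silyl enol ether. In the resulting bicyclo[2.2.1]heptene the C10 enol carbon and an exo C8–S bond are 1,3-related, so one event gives the three-membered ring and frees O15. The demand is a sulfonate-ester sulfur acting as the carbon-bound leaving group.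

19 ⇒ 17 (through 18). The bonds C6–C7 and C8–C9 are cut, and the S–O15 bond behind them. This is the key disconnection: an intramolecular Diels–Alder reaction of a vinylsulfonate tethered through O15 onto the 2-siloxycyclopentadiene of 17. It removes the cage, the quaternary C6 and three stereocentres, leaving a bicyclic diene whose only stereogenic ring atom among the reacting carbons is C1. The forward step must add the dienophile to the diene face syn to C15, with C7 on C6.

17 ⇒ 15 (through 16). The enol O–Si bond is cut and C15 returns to the ester level. Masking the ketone as the diene allows the ester to be reduced without a redox detour. The demand is enolisation at the hindered C6–H.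

15 ⇒ 11 (through 13). The C10–C14 bond and the C9=C10 unsaturation are removed. Both come from ketone enolate chemistry at C10. Enolisation must be regioselective for C10 over C6.

11 ⇒ 8 (through 10). The C11–O bond is cut back to the C6=C11 alkene. Anti-Markovnikov hydration puts oxygen on C11 and hydrogen on C6. The alkene lies between two quaternary carbons, so a small hydroborating agent is needed.

8 ⇒ 5 (through 7 and 6). The C3–O bond and the C3–H and C4–H bonds are cut back to the C4 ketone. The ketone can enolise only toward C3, and both carbinol configurations follow from hydride attack anti to the axial groups on C1 and C5. The demand is facial selectivity in the double reduction.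

5 ⇒ 4. Both C5–CH3 bonds are cut. Deconjugative dialkylation of the enone installs the gem-dimethyl group and moves the alkene to C6=C11, where oxygen is needed next.

4 ⇒ 3 ⇒ 1 + 2. The C5–C6 bond (aldol condensation) and the C1–C2 bond (Michael addition) are cut. A catalytic enantioselective Michael addition of a β-keto ester sets C1, the one stereocentre that controls all the others.

## Other disconnections considered

Alternative 1: (the first that comes to mind) cut C8–C10 and C9–C10. The forward key step would be an intramolecular cyclopropanation of a cyclopentene C8=C9 by a carbene at C10, generated from diazoketone A1 with a copper or dirhodium catalyst, to give cage ketone A2 (the silyl ether of 21). The step would form only the three-membered ring. In A1, C6 must already be quaternary and carry the acyl group between C5 and C1, in a trans relationship to C15 across a hydrindene. That C6–C11 bond would have to be made by acylation or alkylation at a carbon flanked by two quaternary centres, with separate control of C1 against C6. The chosen plan makes C6 quaternary in the cage-forming step itself, from a planar diene terminus and a CH2 partner.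

Alternative 2: cut C9–C10 together with C11–O. The forward key step would be buffered acetolysis of norbornenyl mesylate A3: the C10=C11 alkene would assist ionisation at C9, and acetate would be expected to capture the nortricyclyl cation at C11 from the open C7 side. The functional outcome is attractive, but A3 needs ring A fused endo at C1 (C2 endo, ester exo). The intramolecular Diels–Alder reaction that would have to deliver A3 closes a four-atom tether from a diene terminus, and this is expected to go exo (smaller torsion about C1–C6), which gives the wrong C1 configuration. That cycloaddition would also have to join the two fully substituted carbons C1 and C6 next to CMe2, and a tertiary, methyl-bearing C10 invites Wagner–Meerwein shifts during ionisation.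

Alternative 3: copy the presumed biosynthesis and cut C9–C10 by 1,3-proton loss. Ionisation of tertiary alcohol A4 would give the C10 cation; loss of the C9 proton through the corner-protonated cyclopropane would close the cage to A5, and C11 would then be hydroxylated. Proton loss from C14 (exocyclic alkene) and skeletal shifts would be expected to compete with cyclopropane closure. The C11 oxygen would have to be added by an undirected C–H oxidation, with no handle for site (C11 against C7 or C2) or configuration. The chosen plan carries the C11 oxygen from the start as the carbonyl that activates the key step.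

Key step: step 13

Remarks and assumptions:
- Numbering: local numbering as defined above; in the indene names of 4–17, indene C7a/C7/C6/C5/C4/C3a/C3/C2/C1 are local C1/C2/C3/C4/C5/C6/C11/C10/C9.
- Step 1: the pseudoenantiomer of the cinchona catalyst that gives the R adduct is assumed; the sense of induction is assigned by analogy and would be confirmed on 4.
- Compounds 9–15: the configurations drawn at local C6, C11 and C10 are those expected from attack anti to the C1 ester; they are erased later (C11 becomes a ketone in 11, C10 and C6 become sp2 in 15 and 16) and do not affect the route.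

## Steps

Step 1
Reactants: 1 methyl 2-oxocyclopentane-1-carboxylate; 2 but-3-en-2-one (methyl vinyl ketone)
Product: 3 methyl (R)-2-oxo-1-(3-oxobutyl)cyclopentane-1-carboxylate
Conditions: 6′-hydroxy cinchona alkaloid bifunctional catalyst (10 mol %), CH2Cl2, −24 °C
Reagents that add atoms: none
Why: Catalytic enantioselective Michael addition of a cyclic β-keto ester to an enone; the catalyst (quinuclidine base, phenolic hydrogen-bond donor) should shield one face of the ester enolate and set the quaternary C1, the only stereocentre carried unchanged to the target.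

Step 2
Reactants: 3 methyl (R)-2-oxo-1-(3-oxobutyl)cyclopentane-1-carboxylate
Product: 4 methyl (7aR)-5-oxo-2,3,5,6,7,7a-hexahydro-1H-indene-7a-carboxylate
Conditions: p-TsOH·H2O (10 mol %), toluene, reflux, Dean–Stark
Reagents that add atoms: none
Why: Acid-catalysed intramolecular aldol condensation (second half of a Robinson annulation): the methyl ketone enol attacks the ring ketone and dehydration gives the conjugated enone; acid is chosen so that no retro-Michael path can erode C1.

Step 3
Reactants: 4 methyl (7aR)-5-oxo-2,3,5,6,7,7a-hexahydro-1H-indene-7a-carboxylate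
Product: 5 methyl (7aR)-4,4-dimethyl-5-oxo-2,4,5,6,7,7a-hexahydro-1H-indene-7a-carboxylate
Conditions: KOtBu (2.5 equiv), t-BuOH, rt; MeI (3 equiv), 0 °C to rt
Reagents that add atoms: iodomethane CI
Why: Deconjugative α,α-dialkylation of a cyclohexenone: KOtBu gives the extended dienolate by γ-deprotonation at C11, MeI alkylates at the α-carbon C5, and a second deprotonation/alkylation makes C5 quaternary, which locks the double bond at C6=C11; the non-enolisable C1 ester is untouched.

Step 4
Reactants: 5 methyl (7aR)-4,4-dimethyl-5-oxo-2,4,5,6,7,7a-hexahydro-1H-indene-7a-carboxylate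
Product: 6 methyl (7aR)-6-hydroxy-4,4-dimethyl-5-oxo-2,4,5,7a-tetrahydro-1H-indene-7a-carboxylate (diosphenol)
Conditions: KOtBu (2 equiv), O2 (1 atm), t-BuOH–THF, 0 °C to rt; AcOH quench
Reagents that add atoms: dioxygen O=O
Why: Base-mediated autoxidation of a ketone: the only possible enolate (toward C3, since C5 is quaternary) traps O2 to the α-hydroperoxide, which loses water to the 1,2-dione and is isolated as its enol; no new stereocentre.

Step 5
Reactants: 6 methyl (7aR)-6-hydroxy-4,4-dimethyl-5-oxo-2,4,5,7a-tetrahydro-1H-indene-7a-carboxylate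
Product: 7 methyl (5R,6S,7aR)-5,6-dihydroxy-4,4-dimethyl-2,4,5,6,7,7a-hexahydro-1H-indene-7a-carboxylate
Conditions: NaBH4 (3 equiv), MeOH, −20 °C to rt
Reagents that add atoms: none
Why: Double carbonyl reduction under substrate control: the C1 ester and one C5 methyl are syn-axial on one face of ring A, so hydride should add to the C4 carbonyl from the opposite face (axial attack, equatorial O4) and, after ketonisation of the enediol to the C3 ketone, again from that face (axial attack is blocked by the two syn-axial groups, so O3 ends axial); this is the behaviour of 4,4-dimethyl-3-oxo and 2-oxo steroids and gives the cis diol cis to the ester.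

Step 6
Reactants: 7 methyl (5R,6S,7aR)-5,6-dihydroxy-4,4-dimethyl-2,4,5,6,7,7a-hexahydro-1H-indene-7a-carboxylate
Product: 8 methyl (5R,6S,7aR)-5,6-(isopropylidenedioxy)-4,4-dimethyl-2,4,5,6,7,7a-hexahydro-1H-indene-7a-carboxylate
Conditions: 2,2-dimethoxypropane, PPTS (cat.), CH2Cl2, rt
Reagents that add atoms: 2,2-dimethoxypropane COC(C)(C)OC
Why: Acid-catalysed transacetalisation; the cis-1,2-diol forms the five-membered isopropylidene acetal, which masks both secondary alcohols through the base, hydride and oxidation steps that follow.

Step 7
Reactants: 8 methyl (5R,6S,7aR)-5,6-(isopropylidenedioxy)-4,4-dimethyl-2,4,5,6,7,7a-hexahydro-1H-indene-7a-carboxylate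
Product: 10 methyl (3S,3aS,5R,6S,7aR)-3-hydroxy-5,6-(isopropylidenedioxy)-4,4-dimethyloctahydro-1H-indene-7a-carboxylate, via alkylborane 9 (not isolated)
Conditions: BH3·THF (3 equiv), THF, 0 °C to rt; then NaOH (aq), H2O2, 0 °C to rt
Reagents that add atoms: borane–tetrahydrofuran B.C1CCOC1 (boron in 9 only); hydrogen peroxide OO
Why: Hydroboration–oxidation: BH3 should add syn and anti-Markovnikov to the trisubstituted C6=C11 bond (boron on C11, hydrogen on C6) from the face opposite the C1 ester, as with 4,4-dimethyl-5-ene steroids, and alkaline H2O2 oxidises C–B with retention; the hindered neopentyl ester reacts much more slowly, and the two new centres are not kept.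

Step 8
Reactants: 10 methyl (3S,3aS,5R,6S,7aR)-3-hydroxy-5,6-(isopropylidenedioxy)-4,4-dimethyloctahydro-1H-indene-7a-carboxylate
Product: 11 methyl (3aS,5R,6S,7aR)-5,6-(isopropylidenedioxy)-4,4-dimethyl-3-oxooctahydro-1H-indene-7a-carboxylate
Conditions: Dess–Martin periodinane, CH2Cl2, rt
Reagents that add atoms: none
Why: Dess–Martin oxidation of the secondary alcohol to the C11 ketone under near-neutral conditions that leave the acetal and the C6 hydrogen alone.

Step 9
Reactants: 11 methyl (3aS,5R,6S,7aR)-5,6-(isopropylidenedioxy)-4,4-dimethyl-3-oxooctahydro-1H-indene-7a-carboxylate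
Product: 13 methyl (2S,3aS,5R,6S,7aR)-5,6-(isopropylidenedioxy)-2,4,4-trimethyl-3-oxooctahydro-1H-indene-7a-carboxylate, via lithium enolate 12 (not isolated)
Conditions: LiN(i-Pr)2, THF, −78 °C; MeI, −78 to −30 °C
Reagents that add atoms: lithium diisopropylamide CC(C)[N-]C(C)C.[Li+] (lithium in 12 only); iodomethane CI
Why: Kinetic enolate alkylation: the amide base removes a proton from the accessible C10 methylene, not from the C6 methine flanked by two quaternary carbons, and MeI adds C14 from the face away from the C1 ester; the new centre becomes sp2 in step 10.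

Step 10
Reactants: 13 methyl (2S,3aS,5R,6S,7aR)-5,6-(isopropylidenedioxy)-2,4,4-trimethyl-3-oxooctahydro-1H-indene-7a-carboxylate
Product: 15 methyl (3aS,5R,6S,7aS)-5,6-(isopropylidenedioxy)-2,4,4-trimethyl-3-oxo-3,3a,4,5,6,7-hexahydro-7aH-indene-7a-carboxylate, via trimethylsilyl enol ether 14 (not isolated)
Conditions: Me3SiOTf, Et3N, CH2Cl2, 0 °C; then Pd(OAc)2 (1.1 equiv), MeCN, rt
Reagents that add atoms: trimethylsilyl trifluoromethanesulfonate C[Si](C)(C)OS(=O)(=O)C(F)(F)F (silicon in 14 only)
Why: Saegusa–Ito oxidation: soft enolisation gives the more substituted C10=C11 silyl enol ether, Pd(OAc)2 forms the palladium enolate, and β-hydride elimination toward C9 gives the 2-methylcyclopentenone with release of zerovalent palladium; unsaturation toward C6–C1 is impossible because C1 has no hydrogen.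

Step 11
Reactants: 15 methyl (3aS,5R,6S,7aS)-5,6-(isopropylidenedioxy)-2,4,4-trimethyl-3-oxo-3,3a,4,5,6,7-hexahydro-7aH-indene-7a-carboxylate
Product: 16 methyl (5R,6S,7aS)-3-[(tert-butyldimethylsilyl)oxy]-5,6-(isopropylidenedioxy)-2,4,4-trimethyl-4,5,6,7-tetrahydro-7aH-indene-7a-carboxylate
Conditions: t-BuMe2SiOTf, Et3N, CH2Cl2, 0 °C to rt
Reagents that add atoms: tert-butyldimethylsilyl trifluoromethanesulfonate CC(C)(C)[Si](C)(C)OS(=O)(=O)C(F)(F)F
Why: Soft enolisation of an enone: O-silylation activates the ketone and Et3N removes the only acidic proton, the α′ hydrogen on C6 (C1 is quaternary, so there is no γ-proton), giving the cross-conjugated 2-siloxycyclopentadiene; C6 becomes sp2, the quaternary C1 blocks 1,5-hydrogen shifts, and the ketone is masked for step 12.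

Step 12
Reactants: 16 methyl (5R,6S,7aS)-3-[(tert-butyldimethylsilyl)oxy]-5,6-(isopropylidenedioxy)-2,4,4-trimethyl-4,5,6,7-tetrahydro-7aH-indene-7a-carboxylate
Product: 17 [(5R,6S,7aS)-3-[(tert-butyldimethylsilyl)oxy]-5,6-(isopropylidenedioxy)-2,4,4-trimethyl-4,5,6,7-tetrahydro-7aH-inden-7a-yl]methanol
Conditions: i-Bu2AlH (3 equiv), CH2Cl2, −78 to 0 °C; aq. potassium sodium tartrate (KNaC4H4O6)
Reagents that add atoms: none
Why: Hydride reduction of the neopentyl methyl ester to the primary alcohol C15–OH; the silyl dienol ether and the acetal are inert to the aluminium hydride, so the C11 carbonyl needs no redox detour.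

Step 13
Reactants: 17 [(5R,6S,7aS)-3-[(tert-butyldimethylsilyl)oxy]-5,6-(isopropylidenedioxy)-2,4,4-trimethyl-4,5,6,7-tetrahydro-7aH-inden-7a-yl]methanol
Product: 19 bridged δ-sultone silyl enol ether (bicyclo[2.2.1]heptene C6–C7–C8–C9–C10=C11 with C1 as one-carbon bridge; ring A and 3,4-O-isopropylidene retained; 11-OSi(t-Bu)Me2; ring S–O15–C15–C1–C9–C8 with sulfur exo on C8), via vinylsulfonate ester 18 (not isolated)
Conditions: ClCH2CH2SO2Cl, Et3N, CH2Cl2, −20 to 0 °C; then toluene, BHT (cat.), 80 °C
Reagents that add atoms: 2-chloroethanesulfonyl chloride ClCCS(Cl)(=O)=O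
Why: Sulfonylation of the neopentyl alcohol with ethenesulfonyl chloride formed in situ gives 18, whose electron-poor alkene lies over the electron-rich 2-siloxycyclopentadiene and should add in an intramolecular Diels–Alder reaction on warming; the closest known reaction type is the intramolecular [4+2] cycloaddition of vinylsulfonates of dienols to sultones and, in bond-set terms, the Michael–Michael bicycloannulation of cross-conjugated cyclopentenone dienolates with vinyl sulfones. Two bonds form, C6–C7 and C8–C9. The carbocyclic six-membered ring C6–C7–C8–C9–C10–C11 closes by suprafacial [4+2] addition across the diene termini C6 and C9 (giving the bicyclo[2.2.1]heptene with C1 as bridge), and the six-membered sultone ring S–O15–C15–C1–C9–C8 closes through the C8–C9 bond, its three-atom tether anchored on C1. The new stereocentres are C6, C9 and C8: C6 and C9 are set together because the tether from C15 can reach only the diene face syn to C15, so the C7–C8 bridge ends syn to C15 and C2 of ring A anti to it, as in the target, and C8 carries sulfur exo (toward C1), the only orientation the short tether allows. The selectivity needed is regiochemical (C7 to C6, C8 to C9; the reverse mode would also give a six-membered sultone): the siloxy group on C11 puts the largest HOMO coefficient on C6, which pairs with the electrophilic CH2 terminus, and the sulfonyl-bearing carbon goes to the unhindered C9–H rather than to C6, which is flanked by C5 and C1. Without the tether a dienophile would be expected on the other face, away from the axial C15 and the axial C5 methyl, so the tether overrides the substrate bias. In one operation the step should create the fully substituted C6 with a CH2 partner, the bicyclic core and three stereocentres, and leave the C8–S bond exo, opposite the endo lobe of C10, ready for step 14.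

Step 14
Reactants: 19 bridged δ-sultone silyl enol ether
Product: 21 cage ketone: 15-hydroxy-3,4-O-isopropylidene nortricyclene-fused ketone (C11=O; C8–C9–C10 cyclopropane), via tetrabutylammonium alkyl sulfite 20 (not isolated)
Conditions: Bu4NF (anhydrous, 1.5 equiv), 4 Å MS, THF, 0 to 50 °C; then H2O
Reagents that add atoms: tetrabutylammonium fluoride CCCC[N+](CCCC)(CCCC)CCCC.[F-] (counter-ion of 20 only)
Why: Proposed new method: fluoride cleaves the silyl enol ether to a naked ammonium enolate whose C10 terminus lies about 2.4 Å from C8 on the endo face of the bicyclo[2.2.1] skeleton, directly opposite the exo C8–S bond, so an intramolecular 3-exo-tet displacement should close the C8–C10 cyclopropane and expel the sulfonyl group as the alkyl sulfite 20, which loses SO2 on aqueous work-up to free O15–H; the closest known reaction types are the 1,3-elimination of sulfinate from γ-sulfonyl enolates (cyclopropanes from sulfones) and the base-induced 1,3-elimination of γ-sulfonyloxy ketones to tricyclic cyclopropyl ketones, the new element being a sulfonate-ester sulfur as the carbon-bound nucleofuge; C8 is inverted and C10 becomes quaternary with the configuration the cage dictates.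

Step 15
Reactants: 21 cage ketone (15-hydroxy, 3,4-O-isopropylidene, C11=O)
Product: 22 cage diol: 11,15-dihydroxy-3,4-O-isopropylidene cage with O11 directed toward C7
Conditions: Al(O-i-Pr)3 (3 equiv), i-PrOH–toluene, acetone (0.1 equiv), 100 °C
Reagents that add atoms: none
Why: Meerwein–Ponndorf–Verley reduction under equilibrating conditions: hydride transfer from isopropoxide is reversible in the presence of acetone, so the C11 carbinol should settle in its more stable configuration, oxygen toward the unsubstituted C7 bridge and hydrogen toward C2 of ring A (the bornyl rather than the isobornyl arrangement), which is that of the target; no single-electron step is involved, so the cyclopropyl ketone is not opened.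

Step 16
Reactants: 22 cage diol (11,15-dihydroxy, 3,4-O-isopropylidene)
Product: 24 cage diol diacetate: 11,15-diacetoxy-3,4-dihydroxy cage, via diacetate acetonide 23 (not isolated)
Conditions: Ac2O, DMAP, pyridine, 40 °C; evaporate; then AcOH–H2O (4:1), 45 °C
Reagents that add atoms: acetic anhydride CC(=O)OC(C)=O
Why: DMAP-catalysed acylation takes the primary O15 and the hindered secondary O11 while the diol is masked; aqueous acetic acid then hydrolyses the isopropylidene acetal under conditions too weakly acidic to ionise the cyclopropylcarbinyl acetate; no stereocentre is touched.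

Step 17
Reactants: 24 cage diol diacetate (11,15-diacetoxy-3,4-dihydroxy)
Product: 25 target CNP0111873.1 (4,11,15-triacetoxy-3-hydroxy cage, local numbering)
Conditions: Ac2O (1.3 equiv), pyridine, 0 °C to rt
Reagents that add atoms: acetic anhydride CC(=O)OC(C)=O
Why: Kinetically selective acylation of a cis-1,2-diol: O4 is equatorial, whereas O3 is axial and 1,3-syn to both C15 and the axial C5 methyl (the situation of a steroid 11β-hydroxyl, which resists Ac2O/pyridine); 1,2-acyl migration, if it occurred, would also favour the equatorial O4 ester.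

## Compound list

1 | methyl 2-oxocyclopentane-1-carboxylate | COC(=O)C1CCCC1=O | starting material
2 | but-3-en-2-one (methyl vinyl ketone) | CC(=O)C=C | starting material
3 | methyl (R)-2-oxo-1-(3-oxobutyl)cyclopentane-1-carboxylate | COC(=O)[C@@]1(CCC(C)=O)CCCC1=O | intermediate
4 | methyl (7aR)-5-oxo-2,3,5,6,7,7a-hexahydro-1H-indene-7a-carboxylate | COC(=O)[C@]12CCC(=O)C=C1CCC2 | intermediate
5 | methyl (7aR)-4,4-dimethyl-5-oxo-2,4,5,6,7,7a-hexahydro-1H-indene-7a-carboxylate | COC(=O)[C@]12CCC(=O)C(C)(C)C1=CCC2 | intermediate
6 | methyl (7aR)-6-hydroxy-4,4-dimethyl-5-oxo-2,4,5,7a-tetrahydro-1H-indene-7a-carboxylate | COC(=O)[C@]12C=C(O)C(=O)C(C)(C)C1=CCC2 | intermediate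
7 | methyl (5R,6S,7aR)-5,6-dihydroxy-4,4-dimethyl-2,4,5,6,7,7a-hexahydro-1H-indene-7a-carboxylate | COC(=O)[C@]12C[C@H](O)[C@H](O)C(C)(C)C1=CCC2 | intermediate
8 | methyl (5R,6S,7aR)-5,6-(isopropylidenedioxy)-4,4-dimethyl-2,4,5,6,7,7a-hexahydro-1H-indene-7a-carboxylate | COC(=O)[C@]12C[C@@H]3OC(C)(C)O[C@@H]3C(C)(C)C1=CCC2 | intermediate
9 | alkylborane from 8 (BH2 on indene C3, H on C3a) | COC(=O)[C@]12C[C@@H]3OC(C)(C)O[C@@H]3C(C)(C)[C@@H]1[C@@H](B)CC2 | intermediate
10 | methyl (3S,3aS,5R,6S,7aR)-3-hydroxy-5,6-(isopropylidenedioxy)-4,4-dimethyloctahydro-1H-indene-7a-carboxylate | COC(=O)[C@]12C[C@@H]3OC(C)(C)O[C@@H]3C(C)(C)[C@@H]1[C@@H](O)CC2 | intermediate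
11 | methyl (3aS,5R,6S,7aR)-5,6-(isopropylidenedioxy)-4,4-dimethyl-3-oxooctahydro-1H-indene-7a-carboxylate | COC(=O)[C@]12C[C@@H]3OC(C)(C)O[C@@H]3C(C)(C)[C@@H]1C(=O)CC2 | intermediate
12 | lithium enolate of 11 (indene C2=C3) | COC(=O)[C@]12C[C@@H]3OC(C)(C)O[C@@H]3C(C)(C)[C@@H]1C(O[Li])=CC2 | intermediate
13 | methyl (2S,3aS,5R,6S,7aR)-5,6-(isopropylidenedioxy)-2,4,4-trimethyl-3-oxooctahydro-1H-indene-7a-carboxylate | COC(=O)[C@]12C[C@@H]3OC(C)(C)O[C@@H]3C(C)(C)[C@@H]1C(=O)[C@@H](C)C2 | intermediate
14 | trimethylsilyl enol ether of 13 (indene C2=C3) | COC(=O)[C@]12C[C@@H]3OC(C)(C)O[C@@H]3C(C)(C)[C@@H]1C(O[Si](C)(C)C)=C(C)C2 | intermediate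
15 | methyl (3aS,5R,6S,7aS)-5,6-(isopropylidenedioxy)-2,4,4-trimethyl-3-oxo-3,3a,4,5,6,7-hexahydro-7aH-indene-7a-carboxylate | COC(=O)[C@]12C[C@@H]3OC(C)(C)O[C@@H]3C(C)(C)[C@@H]1C(=O)C(C)=C2 | intermediate
16 | methyl (5R,6S,7aS)-3-[(tert-butyldimethylsilyl)oxy]-5,6-(isopropylidenedioxy)-2,4,4-trimethyl-4,5,6,7-tetrahydro-7aH-indene-7a-carboxylate | COC(=O)[C@]12C[C@@H]3OC(C)(C)O[C@@H]3C(C)(C)C1=C(O[Si](C)(C)C(C)(C)C)C(C)=C2 | intermediate
17 | [(5R,6S,7aS)-3-[(tert-butyldimethylsilyl)oxy]-5,6-(isopropylidenedioxy)-2,4,4-trimethyl-4,5,6,7-tetrahydro-7aH-inden-7a-yl]methanol | OC[C@]12C[C@@H]3OC(C)(C)O[C@@H]3C(C)(C)C1=C(O[Si](C)(C)C(C)(C)C)C(C)=C2 | intermediate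
18 | ethenesulfonate (vinylsulfonate) ester of 17 | C=CS(=O)(=O)OC[C@]12C[C@@H]3OC(C)(C)O[C@@H]3C(C)(C)C1=C(O[Si](C)(C)C(C)(C)C)C(C)=C2 | intermediate
19 | bridged δ-sultone silyl enol ether (Diels–Alder adduct; sulfur exo on C8) | O=S1(=O)OC[C@]23C[C@@H]4OC(C)(C)O[C@@H]4C(C)(C)[C@]25C[C@H]1[C@H]3C(C)=C5O[Si](C)(C)C(C)(C)C | intermediate
20 | tetrabutylammonium salt of the O15 sulfite monoester of 21 | [O-]S(=O)OC[C@]12C[C@@H]3OC(C)(C)O[C@@H]3C(C)(C)[C@]14C[C@@H]5[C@H]2[C@]5(C)C4=O.CCCC[N+](CCCC)(CCCC)CCCC | intermediate
21 | cage ketone (15-hydroxy, 3,4-O-isopropylidene, C11=O) | OC[C@]12C[C@@H]3OC(C)(C)O[C@@H]3C(C)(C)[C@]14C[C@@H]5[C@H]2[C@]5(C)C4=O | intermediate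
22 | cage diol (11,15-dihydroxy, 3,4-O-isopropylidene; O11 toward C7) | OC[C@]12C[C@@H]3OC(C)(C)O[C@@H]3C(C)(C)[C@]14C[C@@H]5[C@H]2[C@]5(C)[C@H]4O | intermediate
23 | cage diacetate acetonide (11,15-diacetoxy, 3,4-O-isopropylidene) | CC(=O)OC[C@]12C[C@@H]3OC(C)(C)O[C@@H]3C(C)(C)[C@]14C[C@@H]5[C@H]2[C@]5(C)[C@H]4OC(C)=O | intermediate
24 | cage diol diacetate (11,15-diacetoxy-3,4-dihydroxy) | CC(=O)OC[C@]12C[C@H](O)[C@H](O)C(C)(C)[C@]13C[C@@H]4[C@H]2[C@]4(C)[C@H]3OC(C)=O | intermediate
25 | CNP0111873.1 (4,11,15-triacetoxy-3-hydroxy cage) | CC(=O)OC[C@]12C[C@H](O)[C@H](OC(C)=O)C(C)(C)[C@]13C[C@@H]1[C@H]2[C@]1(C)[C@H]3OC(C)=O | target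

## Step count and least certain steps

Total step count: 17. Longest linear sequence: 17 (the route is linear from 1 and 2).

Step 14 (Proposed new method). The most likely failure is that the enolate does not displace the sulfonyl carbon: a carbon bearing a sulfonyl group is a poor SN2 centre, so protonation of the enolate by adventitious water or deprotonation at C8 may win over ring closure. Fallback with known chemistry, from 19 back to 21: C8 is lithiated (LiN(i-Pr)2, THF, −78 °C) and the carbanion oxidised with bis(trimethylsilyl) peroxide, the established oxidative desulfonylation of α-sulfonyl carbanions, which should give the C8 ketone with O15–H free, keto alcohol F1. Benzoylation (BzCl, pyridine) gives benzoate F2. NaBH4 should attack the C8 ketone from the endo face, the exo face being covered by C15, to give exo alcohol F3, and MsCl/Et3N gives mesylate F4. Bu4NF then unmasks the C10 enolate, which displaces the exo mesylate in the well-known 1,3-elimination of γ-sulfonyloxy ketones to give cage ketone benzoate F5; K2CO3/MeOH removes the benzoate and returns 21.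

Step 13 (key step). The cycloaddition may be slow because the diene terminus C6 lies between the quaternary C5 and C1, leaving time for hydrolysis of the silyl dienol ether or polymerisation of the vinylsulfonate; the reverse regiochemistry (C8 to C6) is the other possible loss.

Step 5. Facial selectivity may be poor in the second reduction: an alkoxyborohydride on O4 could deliver hydride to the C3 ketone intramolecularly, or hydride could attack C3 first, leading to trans diol. Fallback, from 5 back to 7, separating the two centres: Rubottom oxidation of 5 (LiN(SiMe3)2, Me3SiCl; m-CPBA; dilute acid) gives hydroxy ketone F6 (O3 equatorial, C4 ketone). Base-mediated ketol transposition (K2CO3, MeOH) should move the carbonyl to C3 and leave O4 equatorial, ketol F7. LiBH(s-Bu)3 at −78 °C then adds to the C3 ketone from the face away from the two syn-axial groups to give 7.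

Step 15. Equilibration may be incomplete at the very hindered C11 ketone, leaving a mixture of C11 epimers enriched in the kinetic one (hydride from the open C7 side, oxygen toward ring A). Fallback, from 21 to 23, by inversion instead of equilibration: Ac2O/pyridine acetylates O15 to give acetate F8; NaBH4 gives the kinetic alcohol F9; MsCl/Et3N gives mesylate F10; CsOAc with 18-crown-6 in toluene at 80 °C replaces the mesylate by acetate from the open C7 side (the same outcome by SN2 or by capture of the nortricyclyl cation) and gives 23, which is carried on through the acid treatment of step 16.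

## Further compounds

F1 | step 14 | keto alcohol (C8 ketone, O15–H, silyl enol ether at C10=C11) | OC[C@]12C[C@@H]3OC(C)(C)O[C@@H]3C(C)(C)[C@]14CC(=O)[C@H]2C(C)=C4O[Si](C)(C)C(C)(C)C
F2 | step 14 | O15 benzoate of F1 | O=C(OC[C@]12C[C@@H]3OC(C)(C)O[C@@H]3C(C)(C)[C@]14CC(=O)[C@H]2C(C)=C4O[Si](C)(C)C(C)(C)C)c5ccccc5
F3 | step 14 | exo C8 alcohol from F2 | O=C(OC[C@]12C[C@@H]3OC(C)(C)O[C@@H]3C(C)(C)[C@]14C[C@H](O)[C@H]2C(C)=C4O[Si](C)(C)C(C)(C)C)c5ccccc5
F4 | step 14 | exo C8 mesylate from F3 | O=C(OC[C@]12C[C@@H]3OC(C)(C)O[C@@H]3C(C)(C)[C@]14C[C@H](OS(C)(=O)=O)[C@H]2C(C)=C4O[Si](C)(C)C(C)(C)C)c5ccccc5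
F5 | step 14 | cage ketone O15 benzoate | O=C(OC[C@]12C[C@@H]3OC(C)(C)O[C@@H]3C(C)(C)[C@]14C[C@@H]5[C@H]2[C@]5(C)C4=O)c6ccccc6
F6 | step 5 | methyl (6R,7aR)-6-hydroxy-4,4-dimethyl-5-oxo-2,4,5,6,7,7a-hexahydro-1H-indene-7a-carboxylate (O3 equatorial) | COC(=O)[C@]12C[C@@H](O)C(=O)C(C)(C)C1=CCC2
F7 | step 5 | methyl (5R,7aR)-5-hydroxy-4,4-dimethyl-6-oxo-2,4,5,6,7,7a-hexahydro-1H-indene-7a-carboxylate (transposed ketol) | COC(=O)[C@]12CC(=O)[C@H](O)C(C)(C)C1=CCC2
F8 | step 15 | cage ketone O15 acetate | CC(=O)OC[C@]12C[C@@H]3OC(C)(C)O[C@@H]3C(C)(C)[C@]14C[C@@H]5[C@H]2[C@]5(C)C4=O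
F9 | step 15 | C11-epimeric alcohol (O11 toward C1), O15 acetate | CC(=O)OC[C@]12C[C@@H]3OC(C)(C)O[C@@H]3C(C)(C)[C@]14C[C@@H]5[C@H]2[C@]5(C)[C@@H]4O
F10 | step 15 | mesylate of F9 | CC(=O)OC[C@]12C[C@@H]3OC(C)(C)O[C@@H]3C(C)(C)[C@]14C[C@@H]5[C@H]2[C@]5(C)[C@@H]4OS(C)(=O)=O
A1 | alternative 1 | diazoketone on a trans-fused hydrindene (C6 bears C(=O)C(=N2)CH3, C1 bears CH2OSi(t-Bu)Me2, C8=C9 alkene) | CC(=[N+]=[N-])C(=O)[C@@]12CC=C[C@@]1(CO[Si](C)(C)C(C)(C)C)C[C@@H]3OC(C)(C)O[C@@H]3C2(C)C
A2 | alternative 1 | O15 tert-butyldimethylsilyl ether of 21 | CC(C)(C)[Si](C)(C)OC[C@]12C[C@@H]3OC(C)(C)O[C@@H]3C(C)(C)[C@]14C[C@@H]5[C@H]2[C@]5(C)C4=O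
A3 | alternative 2 | norbornenyl mesylate (C10=C11 alkene, exo C9 mesylate, exo C1 methyl ester, ring A endo on C1) | COC(=O)[C@]12C[C@@H]3OC(C)(C)O[C@@H]3C(C)(C)[C@]14C[C@@H](C(C)=C4)[C@@H]2OS(C)(=O)=O
A4 | alternative 3 | tertiary C10 alcohol on the bicyclo[2.2.1]heptane (C9 and C11 methylene) | CC(C)(C)[Si](C)(C)OC[C@]12C[C@@H]3OC(C)(C)O[C@@H]3C(C)(C)[C@]14C[C@H](C2)[C@](C)(O)C4
A5 | alternative 3 | C11-deoxy cage | CC(C)(C)[Si](C)(C)OC[C@]12C[C@@H]3OC(C)(C)O[C@@H]3C(C)(C)[C@]14C[C@@H]5[C@H]2[C@]5(C)C4
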